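**Retrosynthetic overview**

1. The target is reached from an 8-oxo-17-nor-labdane. Its kinetic C7 enolate is trapped as the enol triflate, and methyl cross-coupling installs C17 and fixes the C7=C8 bond; the diol is then unmasked and acetylated.
2. The decalin comes from an acyclic trienimide by one oxazolidinone-controlled intramolecular Diels–Alder reaction. It forms C5–C10 and C6–C7 together, so ring A (closed through the C1–C4 chain) and ring B arise in the same step. The C6 acyl activator is then excised (LiOOH, Barton decarboxylation).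
3. Enabling feature: ring B is a cyclohexene. Written with an enol ether at C8 (C8–OMe, C8=C9), it is the [4+2] adduct of a C7=C8(OMe)–C9=C10 diene and a C5=C6 dienophile, tethered by C1–C2–C3–C4 of ring A with its C4 gem-dimethyl group.
4. The triene comes from a Horner–Wadsworth–Emmons reaction (C5=C6) and one Tebbe methylenation that makes the 2-methoxydiene (C7) and the C13=C16 methylene from a keto ester.
5. The keto ester with its tetrasubstituted C9=C10 bond comes from three pieces: methyl acetoacetate (C8, C9, C10, C20), a D-glycerate-derived vinyl ketone (C11–C15, Michael addition) and a 2,2-dimethylpentenyl unit (C1–C5, B-alkyl Suzuki–Miyaura coupling of an (E)-enol triflate).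

Key step: step 11

Remark: atoms are numbered as in labdanes (decalin C1–C10, side chain C11–C16, C17 on C8, C18/C19 on C4, C20 on C10), α is the face opposite the C10 methyl group, and 2,2-dimethylpent-4-en-1-ol (1) is taken as a catalogue compound.

**Step 1**
Reactants: 1 2,2-dimethylpent-4-en-1-ol
Product: 2 tert-butyl[(2,2-dimethylpent-4-en-1-yl)oxy]dimethylsilane
Conditions: TBSCl, imidazole, DMF, rt
Reagents that add atoms: tert-butyldimethylsilyl chloride, CC(C)(C)[Si](C)(C)Cl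
Why: Silylation of a primary alcohol (silyl ether protection) masks the future C5 aldehyde; no stereocentre is formed.

**Step 2**
Reactants: 3 methyl (4R)-2,2-dimethyl-1,3-dioxolane-4-carboxylate
Product: 4 (4R)-N-methoxy-N,2,2-trimethyl-1,3-dioxolane-4-carboxamide
Conditions: MeNHOMe·HCl, i-PrMgCl, THF, −20 °C
Reagents that add atoms: N,O-dimethylhydroxylamine hydrochloride, CNOC.Cl
Why: Aminolysis of the ester by the magnesium amide (N-methoxy-N-methylamide formation) runs cold and leaves the chiral-pool α-alkoxy centre (future C14) untouched.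

**Step 3**
Reactants: 4 (4R)-N-methoxy-N,2,2-trimethyl-1,3-dioxolane-4-carboxamide
Product: 5 1-[(4R)-2,2-dimethyl-1,3-dioxolan-4-yl]prop-2-en-1-one
Conditions: CH2=CHMgBr, THF, −78 to 0 °C; inverse quench into cold 1 M aq. HCl
Reagents that add atoms: vinylmagnesium bromide, C=C[Mg]Br
Why: Grignard addition to the N-methoxy-N-methylamide stops at the chelated tetrahedral adduct, so one vinyl group is delivered; the acidic quench keeps the released amine from adding to the enone.

**Step 4**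
Reactants: 5 1-[(4R)-2,2-dimethyl-1,3-dioxolan-4-yl]prop-2-en-1-one, 6 methyl acetoacetate
Product: 7 methyl 2-acetyl-5-[(4R)-2,2-dimethyl-1,3-dioxolan-4-yl]-5-oxopentanoate (both C2 epimers)
Conditions: Et3N (0.1 equiv), CH2Cl2, 0 °C to rt, 6 in excess
Reagents that add atoms: none
Why: Amine-catalysed Michael addition forms C9–C11; only the β-keto ester is acidic enough for Et3N, so C14 should not epimerise, and the new C9 centre is irrelevant because it becomes sp2 in step 5.

**Step 5**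
Reactants: 7 methyl 2-acetyl-5-[(4R)-2,2-dimethyl-1,3-dioxolan-4-yl]-5-oxopentanoate
Product: 8 methyl (2E)-2-{3-[(4R)-2,2-dimethyl-1,3-dioxolan-4-yl]-3-oxopropyl}-3-{[(trifluoromethyl)sulfonyl]oxy}but-2-enoate
Conditions: Tf2O, 25% aq. Me4NOH, toluene, 0–5 °C
Reagents that add atoms: trifluoromethanesulfonic anhydride, O=S(=O)(OS(=O)(=O)C(F)(F)F)C(F)(F)F
Why: O-triflation of the non-chelated tetramethylammonium enolate (stereoselective enol triflate formation) traps the extended enolate, placing OTf trans to the ester, which sets the geometry of the later C9=C10 bond; the anionic charge protects the remote ketone from deprotonation.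

**Step 6**
Reactants: 2 tert-butyl[(2,2-dimethylpent-4-en-1-yl)oxy]dimethylsilane, 8 methyl (2E)-2-{3-[(4R)-2,2-dimethyl-1,3-dioxolan-4-yl]-3-oxopropyl}-3-{[(trifluoromethyl)sulfonyl]oxy}but-2-enoate
Product: 10 methyl (2E)-8-[(tert-butyldimethylsilyl)oxy]-2-{3-[(4R)-2,2-dimethyl-1,3-dioxolan-4-yl]-3-oxopropyl}-3,7,7-trimethyloct-2-enoate, via alkylborane 9 (not isolated)
Conditions: 2, 9-BBN-H, THF, rt; then 8, PdCl2(dppf), AsPh3, Cs2CO3, DMF/H2O, rt
Reagents that add atoms: none
Why: Anti-Markovnikov hydroboration followed by B-alkyl Suzuki–Miyaura coupling joins C1 to C10 with retention of the triflate geometry, so the C1 chain ends trans and the C20 methyl cis to the ester carbon C8.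

**Step 7**
Reactants: 10 methyl (2E)-8-[(tert-butyldimethylsilyl)oxy]-2-{3-[(4R)-2,2-dimethyl-1,3-dioxolan-4-yl]-3-oxopropyl}-3,7,7-trimethyloct-2-enoate
Product: 11 tert-butyl({(6E)-10-[(4S)-2,2-dimethyl-1,3-dioxolan-4-yl]-7-(1-methoxyethenyl)-2,2,6-trimethylundeca-6,10-dien-1-yl}oxy)dimethylsilane
Conditions: Cp2Ti(μ-Cl)(μ-CH2)AlMe2 (3 equiv), pyridine, THF/toluene, −40 °C to rt; aq. NaOH; basic alumina
Reagents that add atoms: Tebbe reagent, C[Al-]1(C)C[Ti](C2C=CC=C2)(C2C=CC=C2)[Cl+]1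
Why: Tebbe methylenation converts the ketone into the C13=C16 methylene and the ester into the 1-methoxyvinyl group, creating the C7=C8(OMe)–C9=C10 diene in one operation; the reagent is non-basic, so C14 is not at risk.

**Step 8**
Reactants: 11 tert-butyl({(6E)-10-[(4S)-2,2-dimethyl-1,3-dioxolan-4-yl]-7-(1-methoxyethenyl)-2,2,6-trimethylundeca-6,10-dien-1-yl}oxy)dimethylsilane
Product: 12 (6E)-10-[(4S)-2,2-dimethyl-1,3-dioxolan-4-yl]-7-(1-methoxyethenyl)-2,2,6-trimethylundeca-6,10-dien-1-ol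
Conditions: Bu4NF, THF, rt
Reagents that add atoms: none
Why: Fluoride desilylation is basic and leaves the acid-labile enol ether and the acetonide intact.

**Step 9**
Reactants: 13 (4S)-4-benzyl-1,3-oxazolidin-2-one, 14 2-(diethoxyphosphoryl)acetic acid
Product: 16 diethyl {2-[(4S)-4-benzyl-2-oxo-1,3-oxazolidin-3-yl]-2-oxoethyl}phosphonate, via mixed pivalic anhydride 15 (not isolated)
Conditions: 14, t-BuCOCl, Et3N, THF, −20 °C; then 13, LiCl, rt
Reagents that add atoms: none
Why: N-acylation of the oxazolidinone through a mixed anhydride occurs at the unhindered phosphonoacetyl carbonyl, not the pivaloyl one.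

**Step 10**
Reactants: 12 (6E)-10-[(4S)-2,2-dimethyl-1,3-dioxolan-4-yl]-7-(1-methoxyethenyl)-2,2,6-trimethylundeca-6,10-dien-1-ol, 16 diethyl {2-[(4S)-4-benzyl-2-oxo-1,3-oxazolidin-3-yl]-2-oxoethyl}phosphonate
Product: 18 (4S)-4-benzyl-3-{(2E,8E)-12-[(4S)-2,2-dimethyl-1,3-dioxolan-4-yl]-9-(1-methoxyethenyl)-4,4,8-trimethyltrideca-2,8,12-trienoyl}-1,3-oxazolidin-2-one, via aldehyde 17 (not isolated)
Conditions: Pr4N[RuO4] (5 mol %), NMO, 4 Å MS, CH2Cl2, rt; then 16, LiCl, i-Pr2NEt, MeCN, rt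
Reagents that add atoms: none
Why: Neutral perruthenate oxidation gives the non-enolisable neopentyl aldehyde, and the mild LiCl/amine Horner–Wadsworth–Emmons reaction should give the (E)-enoyl imide (C5=C6) without harming the enol ether.

**Step 11**
Reactants: 18 (4S)-4-benzyl-3-{(2E,8E)-12-[(4S)-2,2-dimethyl-1,3-dioxolan-4-yl]-9-(1-methoxyethenyl)-4,4,8-trimethyltrideca-2,8,12-trienoyl}-1,3-oxazolidin-2-one
Product: 20 (4S)-4-benzyl-3-{[(14S)-14,15-(isopropylidenedioxy)-8-oxo-17-norlabd-13(16)-en-6α-yl]carbonyl}-1,3-oxazolidin-2-one, via enol ether cycloadduct 19 (not isolated)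
Conditions: Me2AlCl (2.5 equiv), CH2Cl2 (0.005 M), −30 to 0 °C; then 0.5 M aq. HCl, THF, 0 °C
Reagents that add atoms: water, O
Why: Me2AlCl turns the N-enoyl oxazolidinone into a chelated s-cis aluminium imide whose lowered LUMO engages the tethered 2-methoxydiene in a concerted, asynchronous [4+2] cycloaddition (C5–C10 leading, C6–C7 following); the closest known reaction type is the Me2AlCl-promoted intramolecular Diels–Alder reaction of (E,E)-trienoyl oxazolidinones to trans-fused octalins. Ring A closes as a chair-like six-membered ring through the C5–C10 bond and the C1–C4 tether (the C4 gem-dimethyl group favours the folded conformer), and ring B is the cyclohexene made by the two new bonds themselves. C5 and C6 are controlled by the auxiliary, whose benzyl group screens the C6 Re face of the chelate so that the diene adds to the Si faces of C5 and C6; C10 follows from the E geometry of C9=C10 (tether outside, C20 inside) together with the endo transition state, which places the C4 branch anti and gives the trans ring fusion (5α-H, 10β-CH3, 6α-acyl). C9 is set in the work-up, where the cyclic enol ether should be protonated axially from the α face, opposite the C10 methyl group, giving the equatorial side chain (9α-H) that is also expected to be the thermodynamic epimer. The step needs facial, endo and periselectivity: these come from the auxiliary, from Lewis acid activation of the (E)-dienophile, and from the fact that only the enol ether diene and the imide alkene are activated, the C13 methylene being isolated and remote.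

**Step 12**
Reactants: 20 (4S)-4-benzyl-3-{[(14S)-14,15-(isopropylidenedioxy)-8-oxo-17-norlabd-13(16)-en-6α-yl]carbonyl}-1,3-oxazolidin-2-one
Product: 22 (14S)-14,15-(isopropylidenedioxy)-8-oxo-17-norlabd-13(16)-ene-6α-carboxylic acid, via peroxy acid 21 (not isolated)
Conditions: LiOH, H2O2, THF/H2O, 0 °C; Na2SO3; 0.5 M aq. HCl to pH 4, 0 °C
Reagents that add atoms: hydrogen peroxide, OO
Why: Hydroperoxide attacks the exocyclic imide carbonyl selectively (auxiliary cleavage), and the basic medium should equilibrate any 9-epimer to the equatorial side chain.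

**Step 13**
Reactants: 22 (14S)-14,15-(isopropylidenedioxy)-8-oxo-17-norlabd-13(16)-ene-6α-carboxylic acid
Product: 24 (14S)-14,15-(isopropylidenedioxy)-17-norlabd-13(16)-en-8-one, via thiohydroxamate ester 23 (not isolated)
Conditions: 2-mercaptopyridine N-oxide, DCC, DMAP (cat.), CH2Cl2, 0 °C, dark; then t-BuSH, hν (tungsten lamp), rt
Reagents that add atoms: none
Why: Barton decarboxylation removes the activating carbon: the thiohydroxamate ester fragments to CO2 and a secondary C6 radical that is reduced by the thiol, leaving C6 as CH2 and C5 untouched.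

**Step 14**
Reactants: 24 (14S)-14,15-(isopropylidenedioxy)-17-norlabd-13(16)-en-8-one
Product: 25 (14S)-14,15-(isopropylidenedioxy)-17-norlabda-7,13(16)-dien-8-yl trifluoromethanesulfonate
Conditions: KN(SiMe3)2, THF, −78 °C; PhNTf2, −78 to 0 °C
Reagents that add atoms: N-phenylbis(trifluoromethanesulfonimide), O=S(=O)(N(c1ccccc1)S(=O)(=O)C(F)(F)F)C(F)(F)F
Why: Kinetic deprotonation takes the accessible C7 methylene rather than the C9 methine next to quaternary C10, so O-triflation (enol triflate formation) fixes the double bond at C7=C8 and leaves C9 untouched.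

**Step 15**
Reactants: 25 (14S)-14,15-(isopropylidenedioxy)-17-norlabda-7,13(16)-dien-8-yl trifluoromethanesulfonate
Product: 26 (14S)-labda-7,13(16)-diene-14,15-diol acetonide
Conditions: MeMgBr, Fe(acac)3 (5 mol %), THF/NMP, −30 to 0 °C
Reagents that add atoms: methylmagnesium bromide, C[Mg]Br
Why: Iron-catalysed cross-coupling of the alkenyl triflate with the methyl Grignard reagent installs C17 on C8 without moving the C7=C8 bond.

**Step 16**
Reactants: 26 (14S)-labda-7,13(16)-diene-14,15-diol acetonide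
Product: 27 (14S)-labda-7,13(16)-diene-14,15-diol
Conditions: AcOH/H2O/THF (3:1:1), 40 °C
Reagents that add atoms: none
Why: Mild acid hydrolysis of the terminal acetonide should not isomerise the trisubstituted C7=C8 or the C13=C16 alkene.

**Step 17**
Reactants: 27 (14S)-labda-7,13(16)-diene-14,15-diol
Product: 28 (5S,9S,10S,14S)-labda-7,13(16)-diene-14,15-diyl diacetate
Conditions: Ac2O, pyridine, DMAP (cat.), CH2Cl2, rt
Reagents that add atoms: acetic anhydride, CC(=O)OC(C)=O
Why: DMAP-catalysed acylation esterifies both hydroxyl groups with retention at C14.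

**Compound list**

1 | 2,2-dimethylpent-4-en-1-ol | C=CCC(C)(C)CO | starting material
2 | tert-butyl[(2,2-dimethylpent-4-en-1-yl)oxy]dimethylsilane | C=CCC(C)(C)CO[Si](C)(C)C(C)(C)C | intermediate
3 | methyl (4R)-2,2-dimethyl-1,3-dioxolane-4-carboxylate | COC(=O)[C@@H]1OC(C)(C)OC1 | starting material
4 | (4R)-N-methoxy-N,2,2-trimethyl-1,3-dioxolane-4-carboxamide | CON(C)C(=O)[C@@H]1OC(C)(C)OC1 | intermediate
5 | 1-[(4R)-2,2-dimethyl-1,3-dioxolan-4-yl]prop-2-en-1-one | C=CC(=O)[C@@H]1OC(C)(C)OC1 | intermediate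
6 | methyl acetoacetate | COC(=O)CC(C)=O | starting material
7 | methyl 2-acetyl-5-[(4R)-2,2-dimethyl-1,3-dioxolan-4-yl]-5-oxopentanoate (C2 epimers) | COC(=O)C(CCC(=O)[C@@H]1OC(C)(C)OC1)C(C)=O | intermediate
8 | methyl (2E)-2-{3-[(4R)-2,2-dimethyl-1,3-dioxolan-4-yl]-3-oxopropyl}-3-{[(trifluoromethyl)sulfonyl]oxy}but-2-enoate | COC(=O)/C(CCC(=O)[C@@H]1OC(C)(C)OC1)=C(\C)OS(=O)(=O)C(F)(F)F | intermediate
9 | 9-{5-[(tert-butyldimethylsilyl)oxy]-4,4-dimethylpentyl}-9-borabicyclo[3.3.1]nonane | CC(C)(C)[Si](C)(C)OCC(C)(C)CCCB1C2CCCC1CCC2 | intermediate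
10 | methyl (2E)-8-[(tert-butyldimethylsilyl)oxy]-2-{3-[(4R)-2,2-dimethyl-1,3-dioxolan-4-yl]-3-oxopropyl}-3,7,7-trimethyloct-2-enoate | COC(=O)/C(CCC(=O)[C@@H]1OC(C)(C)OC1)=C(\C)CCCC(C)(C)CO[Si](C)(C)C(C)(C)C | intermediate
11 | tert-butyl({(6E)-10-[(4S)-2,2-dimethyl-1,3-dioxolan-4-yl]-7-(1-methoxyethenyl)-2,2,6-trimethylundeca-6,10-dien-1-yl}oxy)dimethylsilane | C=C(OC)/C(CCC(=C)[C@@H]1OC(C)(C)OC1)=C(\C)CCCC(C)(C)CO[Si](C)(C)C(C)(C)C | intermediate
12 | (6E)-10-[(4S)-2,2-dimethyl-1,3-dioxolan-4-yl]-7-(1-methoxyethenyl)-2,2,6-trimethylundeca-6,10-dien-1-ol | C=C(OC)/C(CCC(=C)[C@@H]1OC(C)(C)OC1)=C(\C)CCCC(C)(C)CO | intermediate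
13 | (4S)-4-benzyl-1,3-oxazolidin-2-one | O=C1N[C@@H](Cc2ccccc2)CO1 | starting material
14 | 2-(diethoxyphosphoryl)acetic acid | CCOP(=O)(CC(=O)O)OCC | starting material
15 | 2-(diethoxyphosphoryl)acetic pivalic anhydride | CCOP(=O)(CC(=O)OC(=O)C(C)(C)C)OCC | intermediate
16 | diethyl {2-[(4S)-4-benzyl-2-oxo-1,3-oxazolidin-3-yl]-2-oxoethyl}phosphonate | CCOP(=O)(CC(=O)N1C(=O)OC[C@@H]1Cc1ccccc1)OCC | intermediate
17 | (6E)-10-[(4S)-2,2-dimethyl-1,3-dioxolan-4-yl]-7-(1-methoxyethenyl)-2,2,6-trimethylundeca-6,10-dienal | C=C(OC)/C(CCC(=C)[C@@H]1OC(C)(C)OC1)=C(\C)CCCC(C)(C)C=O | intermediate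
18 | (4S)-4-benzyl-3-{(2E,8E)-12-[(4S)-2,2-dimethyl-1,3-dioxolan-4-yl]-9-(1-methoxyethenyl)-4,4,8-trimethyltrideca-2,8,12-trienoyl}-1,3-oxazolidin-2-one | C=C(OC)/C(CCC(=C)[C@@H]1OC(C)(C)OC1)=C(\C)CCCC(C)(C)/C=C/C(=O)N1C(=O)OC[C@@H]1Cc1ccccc1 | intermediate
19 | (4S)-4-benzyl-3-{[(14S)-14,15-(isopropylidenedioxy)-8-methoxy-17-norlabda-8,13(16)-dien-6α-yl]carbonyl}-1,3-oxazolidin-2-one (5α-H, 10β-CH3) | C=C(CCC1=C(OC)C[C@H](C(=O)N3C(=O)OC[C@@H]3Cc3ccccc3)[C@H]2C(C)(C)CCC[C@]12C)[C@@H]1OC(C)(C)OC1 | intermediate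
20 | (4S)-4-benzyl-3-{[(14S)-14,15-(isopropylidenedioxy)-8-oxo-17-norlabd-13(16)-en-6α-yl]carbonyl}-1,3-oxazolidin-2-one (5α-H, 9α-H, 10β-CH3) | C=C(CC[C@H]1C(=O)C[C@H](C(=O)N3C(=O)OC[C@@H]3Cc3ccccc3)[C@H]2C(C)(C)CCC[C@]12C)[C@@H]1OC(C)(C)OC1 | intermediate
21 | (14S)-14,15-(isopropylidenedioxy)-8-oxo-17-norlabd-13(16)-ene-6α-carboperoxoic acid | C=C(CC[C@H]1C(=O)C[C@H](C(=O)OO)[C@H]2C(C)(C)CCC[C@]12C)[C@@H]1OC(C)(C)OC1 | intermediate
22 | (14S)-14,15-(isopropylidenedioxy)-8-oxo-17-norlabd-13(16)-ene-6α-carboxylic acid | C=C(CC[C@H]1C(=O)C[C@H](C(=O)O)[C@H]2C(C)(C)CCC[C@]12C)[C@@H]1OC(C)(C)OC1 | intermediate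
23 | 2-thioxopyridin-1(2H)-yl (14S)-14,15-(isopropylidenedioxy)-8-oxo-17-norlabd-13(16)-ene-6α-carboxylate | C=C(CC[C@H]1C(=O)C[C@H](C(=O)On3ccccc3=S)[C@H]2C(C)(C)CCC[C@]12C)[C@@H]1OC(C)(C)OC1 | intermediate
24 | (14S)-14,15-(isopropylidenedioxy)-17-norlabd-13(16)-en-8-one (5α-H, 9α-H, 10β-CH3) | C=C(CC[C@H]1C(=O)CC[C@H]2C(C)(C)CCC[C@]12C)[C@@H]1OC(C)(C)OC1 | intermediate
25 | (14S)-14,15-(isopropylidenedioxy)-17-norlabda-7,13(16)-dien-8-yl trifluoromethanesulfonate | C=C(CC[C@H]1C(OS(=O)(=O)C(F)(F)F)=CC[C@H]2C(C)(C)CCC[C@]12C)[C@@H]1OC(C)(C)OC1 | intermediate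
26 | (14S)-labda-7,13(16)-diene-14,15-diol acetonide | C=C(CC[C@H]1C(C)=CC[C@H]2C(C)(C)CCC[C@]12C)[C@@H]1OC(C)(C)OC1 | intermediate
27 | (14S)-labda-7,13(16)-diene-14,15-diol | C=C(CC[C@H]1C(C)=CC[C@H]2C(C)(C)CCC[C@]12C)[C@@H](CO)O | intermediate
28 | (5S,9S,10S,14S)-labda-7,13(16)-diene-14,15-diyl diacetate | C=C(CC[C@H]1C(C)=CC[C@H]2C(C)(C)CCC[C@]12C)[C@@H](COC(C)=O)OC(C)=O | target

**Step count and risks**

Total step count: 17. Longest linear sequence: 15 steps (from 3 through steps 2–8 and 10–17).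

Steps most likely to fail:

1. Step 11. The aluminium Lewis acid may consume the electron-rich methoxydiene (protonolysis, or intermolecular attack through its nucleophilic C7 terminus, which the tether cannot deliver to C5) before the hindered diene, with its inside methyl group, reaches the cycloaddition geometry. Facial control may also erode if warming is needed. The fallback replaces auxiliary control and stoichiometric aluminium by catalyst control. It sets out from 12. Oxidation and Horner–Wadsworth–Emmons reaction as in step 10, but with the achiral phosphonate 3-[2-(diethoxyphosphoryl)acetyl]-1,3-oxazolidin-2-one F1 (made from oxazolidin-2-one and 14 as in step 9), should give the trienimide F2. The cycloaddition is then run with [Cu((R,R)-t-Bu-box)](SbF6)2 (10 mol %, CH2Cl2, rt), a divalent copper bis(oxazoline) complex that binds the imide through both carbonyls and whose tert-butyl group should screen the C6 Re face. This should give the enol ether cycloadduct F3 and, after the same mild acid work-up, the keto imide F4. LiOH/H2O2 cleavage of F4 passes through the same peroxy acid 21 and comes back to the route at acid 22.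

2. Step 5. The enolate may be trapped in part through the chelated form (wrong triflate geometry, hence a cis-fused decalin later), or the aqueous base may damage or epimerise the α-alkoxy ketone. The fallback exchanges the roles of the two C10 substituents so that the reliable chelation-controlled geometry is used. It sets out from 2 and 6. Ozonolysis of 2 should give the aldehyde 4-[(tert-butyldimethylsilyl)oxy]-3,3-dimethylbutanal F5, reduced in the same flask (NaBH4) to the alcohol 4-[(tert-butyldimethylsilyl)oxy]-3,3-dimethylbutan-1-ol F6; the Appel-type iodination (I2, PPh3, imidazole) gives tert-butyl(4-iodo-2,2-dimethylbutoxy)dimethylsilane F7. Alkylation of the dianion of 6 (NaH, then n-BuLi, THF, 0 °C) with F7 should give the β-keto ester methyl 8-[(tert-butyldimethylsilyl)oxy]-7,7-dimethyl-3-oxooctanoate F8, and Michael addition to 5 (Et3N) the adduct F9. The sodium chelate (NaH, then Tf2O) should give the (Z)-enol triflate F10, and Pd(PPh3)4-catalysed coupling with MeZnCl (Negishi methylation, retention) comes back to the route at 10.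

3. Step 7. Methylenation of the hindered conjugated ester may stall, or the methoxydiene may be hydrolysed during the three operations before the cycloaddition. The fallback makes the diene as a silyl dienol ether immediately before the key step. It sets out from 10. One equivalent of the Tebbe reagent at −40 °C should methylenate only the ketone, giving the ester methyl (2E)-8-[(tert-butyldimethylsilyl)oxy]-2-{3-[(4S)-2,2-dimethyl-1,3-dioxolan-4-yl]but-3-en-1-yl}-3,7,7-trimethyloct-2-enoate F11. LiCH2SiMe3 followed by methanol should convert the ester into the methyl ketone (3E)-9-[(tert-butyldimethylsilyl)oxy]-3-{3-[(4S)-2,2-dimethyl-1,3-dioxolan-4-yl]but-3-en-1-yl}-4,8,8-trimethylnon-3-en-2-one F12, and Bu4NF gives the alcohol F13. Oxidation as in step 10 gives the keto aldehyde F14, which reacts in the same flask with 16 to give the enone imide F15. Soft enolisation (i-Pr3SiOTf, Et3N, 0 °C) should give the 2-silyloxydiene F16, and Me2AlCl cycloaddition the silyl enol ether cycloadduct F17. Acid work-up of F17 comes back to the route at 20.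

**Further compounds**

F1 | step 11 | 3-[2-(diethoxyphosphoryl)acetyl]-1,3-oxazolidin-2-one | CCOP(=O)(CC(=O)N1CCOC1=O)OCC
F2 | step 11 | 3-{(2E,8E)-12-[(4S)-2,2-dimethyl-1,3-dioxolan-4-yl]-9-(1-methoxyethenyl)-4,4,8-trimethyltrideca-2,8,12-trienoyl}-1,3-oxazolidin-2-one | C=C(OC)/C(CCC(=C)[C@@H]1OC(C)(C)OC1)=C(\C)CCCC(C)(C)/C=C/C(=O)N1CCOC1=O
F3 | step 11 | 3-{[(14S)-14,15-(isopropylidenedioxy)-8-methoxy-17-norlabda-8,13(16)-dien-6α-yl]carbonyl}-1,3-oxazolidin-2-one | C=C(CCC1=C(OC)C[C@H](C(=O)N3CCOC3=O)[C@H]2C(C)(C)CCC[C@]12C)[C@@H]1OC(C)(C)OC1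
F4 | step 11 | 3-{[(14S)-14,15-(isopropylidenedioxy)-8-oxo-17-norlabd-13(16)-en-6α-yl]carbonyl}-1,3-oxazolidin-2-one | C=C(CC[C@H]1C(=O)C[C@H](C(=O)N3CCOC3=O)[C@H]2C(C)(C)CCC[C@]12C)[C@@H]1OC(C)(C)OC1
F5 | step 5 | 4-[(tert-butyldimethylsilyl)oxy]-3,3-dimethylbutanal | O=CCC(C)(C)CO[Si](C)(C)C(C)(C)C
F6 | step 5 | 4-[(tert-butyldimethylsilyl)oxy]-3,3-dimethylbutan-1-ol | OCCC(C)(C)CO[Si](C)(C)C(C)(C)C
F7 | step 5 | tert-butyl(4-iodo-2,2-dimethylbutoxy)dimethylsilane | ICCC(C)(C)CO[Si](C)(C)C(C)(C)C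
F8 | step 5 | methyl 8-[(tert-butyldimethylsilyl)oxy]-7,7-dimethyl-3-oxooctanoate | COC(=O)CC(=O)CCCC(C)(C)CO[Si](C)(C)C(C)(C)C
F9 | step 5 | methyl 8-[(tert-butyldimethylsilyl)oxy]-2-{3-[(4R)-2,2-dimethyl-1,3-dioxolan-4-yl]-3-oxopropyl}-7,7-dimethyl-3-oxooctanoate | COC(=O)C(CCC(=O)[C@@H]1OC(C)(C)OC1)C(=O)CCCC(C)(C)CO[Si](C)(C)C(C)(C)C
F10 | step 5 | methyl (2Z)-8-[(tert-butyldimethylsilyl)oxy]-2-{3-[(4R)-2,2-dimethyl-1,3-dioxolan-4-yl]-3-oxopropyl}-7,7-dimethyl-3-{[(trifluoromethyl)sulfonyl]oxy}oct-2-enoate | COC(=O)/C(CCC(=O)[C@@H]1OC(C)(C)OC1)=C(\OS(=O)(=O)C(F)(F)F)CCCC(C)(C)CO[Si](C)(C)C(C)(C)C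
F11 | step 7 | methyl (2E)-8-[(tert-butyldimethylsilyl)oxy]-2-{3-[(4S)-2,2-dimethyl-1,3-dioxolan-4-yl]but-3-en-1-yl}-3,7,7-trimethyloct-2-enoate | COC(=O)/C(CCC(=C)[C@@H]1OC(C)(C)OC1)=C(\C)CCCC(C)(C)CO[Si](C)(C)C(C)(C)C
F12 | step 7 | (3E)-9-[(tert-butyldimethylsilyl)oxy]-3-{3-[(4S)-2,2-dimethyl-1,3-dioxolan-4-yl]but-3-en-1-yl}-4,8,8-trimethylnon-3-en-2-one | CC(=O)/C(CCC(=C)[C@@H]1OC(C)(C)OC1)=C(\C)CCCC(C)(C)CO[Si](C)(C)C(C)(C)C
F13 | step 7 | (3E)-3-{3-[(4S)-2,2-dimethyl-1,3-dioxolan-4-yl]but-3-en-1-yl}-9-hydroxy-4,8,8-trimethylnon-3-en-2-one | CC(=O)/C(CCC(=C)[C@@H]1OC(C)(C)OC1)=C(\C)CCCC(C)(C)CO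
F14 | step 7 | (6E)-7-acetyl-10-[(4S)-2,2-dimethyl-1,3-dioxolan-4-yl]-2,2,6-trimethylundeca-6,10-dienal | CC(=O)/C(CCC(=C)[C@@H]1OC(C)(C)OC1)=C(\C)CCCC(C)(C)C=O
F15 | step 7 | (4S)-3-{(2E,8E)-9-acetyl-12-[(4S)-2,2-dimethyl-1,3-dioxolan-4-yl]-4,4,8-trimethyltrideca-2,8,12-trienoyl}-4-benzyl-1,3-oxazolidin-2-one | CC(=O)/C(CCC(=C)[C@@H]1OC(C)(C)OC1)=C(\C)CCCC(C)(C)/C=C/C(=O)N1C(=O)OC[C@@H]1Cc1ccccc1
F16 | step 7 | (4S)-4-benzyl-3-{(2E,8E)-12-[(4S)-2,2-dimethyl-1,3-dioxolan-4-yl]-4,4,8-trimethyl-9-{1-[(triisopropylsilyl)oxy]ethenyl}trideca-2,8,12-trienoyl}-1,3-oxazolidin-2-one | C=C(O[Si](C(C)C)(C(C)C)C(C)C)/C(CCC(=C)[C@@H]1OC(C)(C)OC1)=C(\C)CCCC(C)(C)/C=C/C(=O)N1C(=O)OC[C@@H]1Cc1ccccc1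
F17 | step 7 | (4S)-4-benzyl-3-{[(14S)-14,15-(isopropylidenedioxy)-8-[(triisopropylsilyl)oxy]-17-norlabda-8,13(16)-dien-6α-yl]carbonyl}-1,3-oxazolidin-2-one | C=C(CCC1=C(O[Si](C(C)C)(C(C)C)C(C)C)C[C@H](C(=O)N3C(=O)OC[C@@H]3Cc3ccccc3)[C@H]2C(C)(C)CCC[C@]12C)[C@@H]1OC(C)(C)OC1
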